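## Structural features

The target is an open-chain decane (C1 benzylic, used as the numbering throughout) with a 3,4-dimethoxyphenyl ring on C1 and a pentyl tail from C6 to C10; the benzene ring is the only ring. Two oxygen-bearing stereocentres, C3 (acetoxy, S) and C5 (free hydroxyl, S), are separated only by the C4 methylene, so the compound is the 3-monoacetate of an anti-1,3-diol. The fragile points are the secondary acetate with a free hydroxyl 1,3 to it (acyl migration or loss under basic conditions) and the electron-rich arene, which is easily oxidised and makes any benzylic leaving group in an intermediate prone to ionise. The carbon skeleton is easy to assemble; the real difficulty is to place two secondary oxygens anti on a flexible chain and to tell them apart, one acylated and one free, without a late regioselective acylation. The key step uses the fact that C3 is 1,3 to the benzylic carbon C1: an acetoxy group first placed on C1 next to a C2=C3 alkene can be moved to C3 across one face of the C1–C2–C3 unit, the new C1=C2 bond ending up conjugated with the arene. That one operation sets C3, puts the acetyl group on the C3 oxygen while the C5 oxygen is still masked, and leaves a styrene that needs only saturation.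

## Logic of the disconnections

14 to 13: the O–H bond at C5 is traced back to an O–Si bond. The last step then touches only the C5 oxygen and the two oxygens stay distinguishable throughout. The forward step must remove silicon without moving or cleaving the C3 acetate.

13 to 12: unsaturation is reintroduced between C1 and C2. This makes the C3 acetate allylic and exposes the 1,3-relationship to C1. The forward step must saturate a styrene without hydrogenolysis of the allylic C3–O bond.

12 to 10: the C3–O bond is cut, the acetate is returned to C1 and the alkene moves to C2=C3. C1 thereby becomes a benzylic carbinol carbon, which an aldehyde addition can set, and the C3 centre and the placing of the acetyl group both derive from it. The forward step must transfer configuration completely and on one face.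

10 to 9: the acetyl C–O bond is cut. The gain is a plain allylic alcohol. The forward acylation must not ionise the benzylic C1–O bond.

9 to 5 and 6: the C1–C2 bond is cut between an aryl aldehyde and an E alkenyl metal derived from a terminal alkyne. This is the convergent point, and it sets C1 and the alkene geometry together. The forward step needs catalyst-controlled facial selectivity that ignores the remote C5 centre.

5 to 4: the Si–O bond is cut. The protecting group has to survive organoboron, organozinc, acylation and divalent palladium and still come off under mild acid.

4 to 2 and 3: the C3–C4 bond is cut, a homopropargylic alcohol being an epoxide plus acetylide. The C5 centre is then simply the epoxide carbon. The forward opening must occur only at the unsubstituted carbon.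

2 to 1: the single enantiomer is traced to the racemate by resolution. No bond is cut; the demand is a high selectivity factor and a clean separation of epoxide from diol.

## Other disconnections considered

Alternative 1: The cuts are C6–C7 and later C1–C2, both carbinol carbons coming from the C2-symmetric bis-epoxide (2R,4R)-1,2:4,5-diepoxypentane A1.
- Forward key step: a butyl Grignard reagent with a catalytic copper salt would open one of the two equivalent oxiranes of A1 at its CH2 end to give (2S)-1-[(2R)-oxiran-2-yl]heptan-2-ol A2. C5 then already carries its free hydroxyl and C3 is still held as an epoxide. Silylation, opening of the second oxirane by a 3,4-dimethoxybenzyl organometallic, acetylation and desilylation would lead through 13 to 14.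
- In its favour: both stereocentres come from one catalyst-controlled source and are never at risk afterwards, the oxygens are differentiated by the order of events, and only SN2 chemistry is needed.
- Against it here: the mono-opening is statistical unless conversion is held back, A1 is a volatile bifunctional alkylating agent that itself takes about three steps to make, electron-rich benzyl Grignard reagents tend to homocouple, and the acetyl group needs its own step.
- Comparison: on structure this plan is the better one for stereochemical security, since no step can leak configuration, whereas the chosen plan depends on complete transfer through an ionisable ester. On mechanism the chosen plan does more in one step and has no statistical step. On step count the two are about equal once the preparation of A1 is counted.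

Alternative 2: The cut is C2–C3, and the acetyl carbonyl carbon is recognised as a former lactone carbonyl.
- Forward key step: the lithium enolate of (5S)-5-pentyldihydrofuran-2(3H)-one A3 would be alkylated by 4-(2-iodoethyl)-1,2-dimethoxybenzene A4 on the ring face away from the pentyl group. This would give (3S,5S)-3-[2-(3,4-dimethoxyphenyl)ethyl]-5-pentyldihydrofuran-2(3H)-one A5. One equivalent of a methyl organometallic would open the lactone to (3S,5S)-3-[2-(3,4-dimethoxyphenyl)ethyl]-5-hydroxydecan-2-one A6. After silylation, a Baeyer–Villiger oxidation would insert oxygen between C3 and the acetyl carbon with retention, arriving at 13.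
- In its favour: 1,3-induction across a five-membered ring is dependable and needs no further chiral reagent, all chain and acetyl carbons are already present in A5, and the C5 oxygen is revealed in the step that creates the methyl ketone.
- Against it here: a 2-arylethyl iodide is prone to E2 loss of HI under enolate conditions, the trans selectivity of such alkylations is good but not complete, single addition to a lactone is hard to stop (A6 would sit largely as its cyclic hemiketal), and the peracid must spare the dimethoxyarene.
- Comparison: structurally it is the equal of the chosen plan in how directly it maps onto the target, and it is better in that no benzylic leaving group ever appears. Mechanistically it replaces one risk (ionisation) by three moderate ones. In step count it is about equal once A3 and A4 have been made.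

Alternative 3: The cut is C3–C4.
- Forward key step: 3-(3,4-dimethoxyphenyl)propyl N,N-diisopropylcarbamate A7 would be deprotonated next to oxygen by s-BuLi with (+)-sparteine. The lithiated carbamate would add to boron of tert-butyldimethyl{[(2R)-1-(4,4,5,5-tetramethyl-1,3,2-dioxaborolan-2-yl)heptan-2-yl]oxy}silane A8 (R by priority; the same arrangement in space as 5S of the target). In the ate complex the C4 methylene would shift from boron to C3 with loss of the carbamate, giving tert-butyl{[(3S,5S)-1-(3,4-dimethoxyphenyl)-3-(4,4,5,5-tetramethyl-1,3,2-dioxaborolan-2-yl)decan-5-yl]oxy}dimethylsilane A9. Oxidation of the C–B bond with retention, acetylation and desilylation would end at 14 through 13.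
- In its favour: it is the most convergent of the four plans, each stereocentre is set by a reagent independently of the other, and the 1,2-shift is stereospecific by mechanism.
- Against it here: A8 has a silyloxy group β to boron, so its ate complex can fragment by β-elimination instead of migrating; the scarcer sparteine enantiomer (or a surrogate) is needed in stoichiometric amount with an alkyllithium at low temperature; and the dimethoxyarene offers competing sites of lithiation.
- Comparison: in stereochemical reliability of the key event it is better than the chosen plan, provided elimination does not intervene. In convergence and length of the longest sequence it is equal or better by about one step. The chosen plan is better in practicality (a catalytic simple palladium salt near room temperature) and in that the acetate needs no separate step.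

Key step: step 6

Remarks before the steps:
- Check of the key pair: with the acetate leaving C1 and arriving at C3 on one face, (1R,2E)-10 maps onto (1E,3R)-12, and 3R becomes 3S on saturation by a change of priority alone. The structures of 10 and 12 are therefore kept unchanged.
- One labelling correction: wherever the C1 carbinol is held at the alkyne oxidation level (fallback of step 4), the alkynyl carbon outranks the aryl carbon. The same arrangement in space is 1S there, and the chiral catalyst has to be chosen for the S propargylic alcohol.
- Changes to the design ahead of the key step: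
  - the C1 carbinol and the E alkene are made together by an alkenylzinc addition, one step in place of alkyne addition plus trans-reduction;
  - 10 is never exposed to acidic silica;
  - the C5 oxygen stays silylated through step 6;
  - the styrene is reduced by diimide generated at room temperature.
- Abbreviations: salen = N,N'-bis(3,5-di-tert-butylsalicylidene)cyclohexane-1,2-diamine dianion; (+)-MIB = (2R)-3-exo-morpholinoisoborneol; NBSH = 2-nitrobenzenesulfonohydrazide.
- Assumption: the senses of the hydrolytic resolution (step 1) and of the alkenylzinc addition (step 4) are assigned by analogy with close relatives of 1 and 6; each would be verified on the first batch and the mirror-image catalyst used if needed.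

## Route

Step 1
Reactants: 1 racemic 2-pentyloxirane (1,2-epoxyheptane)
Product: 2 (2S)-2-pentyloxirane
Conditions: (S,S)-(salen)Co(OAc) (0.5 mol%), H2O (0.55 equiv), neat, 0 °C → rt; distillation
Reagents that add atoms: none
Why: Hydrolytic kinetic resolution: the chiral salen complex of trivalent cobalt should hydrate the R epoxide much faster, so that 2 remains and is distilled from the diol. No stereocentre is made; one enantiomer is removed, in the sense usual for simple alkyl oxiranes with this ligand series.

Step 2
Reactants: 2 (2S)-2-pentyloxirane; 3 lithium acetylide–ethylenediamine complex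
Product: 4 (4S)-non-1-yn-4-ol
Conditions: DMSO, 0 °C → rt; then H2O
Reagents that add atoms: none
Why: SN2 opening of a terminal epoxide by acetylide at the unsubstituted carbon. The C–O bond at the stereocentre is not touched, so the future C5 (S) is carried over unchanged.

Step 3
Reactants: 4 (4S)-non-1-yn-4-ol
Product: 5 tert-butyldimethyl{[(4S)-non-1-yn-4-yl]oxy}silane
Conditions: TBSCl, imidazole, DMF, rt
Reagents that add atoms: tert-butyldimethylsilyl chloride, CC(C)(C)[Si](C)(C)Cl
Why: Standard silylation of a secondary alcohol. The silyl ether is needed later: a free C5 hydroxyl would compete as an internal nucleophile under divalent palladium, and the group keeps the two oxygens distinct to the end.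

Step 4
Reactants: 5 tert-butyldimethyl{[(4S)-non-1-yn-4-yl]oxy}silane; 6 3,4-dimethoxybenzaldehyde (veratraldehyde)
Product: 9 (1R,2E,5S)-5-[(tert-butyldimethylsilyl)oxy]-1-(3,4-dimethoxyphenyl)dec-2-en-1-ol, via E-alkenyldicyclohexylborane 7 (not isolated), via E-alkenyl(methyl)zinc 8 (not isolated)
Conditions: Cy2BH (from BH3·SMe2 and cyclohexene), toluene, 0 °C → rt; Me2Zn, −78 °C; (+)-MIB (5 mol%), then 6, −20 → 0 °C; then H2O
Reagents that add atoms: none
Why: Catalytic asymmetric addition of an alkenylzinc to an aldehyde: syn-hydroboration fixes the E alkene in 7, boron-to-zinc exchange gives 8, and the zinc aminoalkoxide from (+)-MIB should deliver the alkenyl group to the Re face of 6, which sets C1 as R. The sense is assigned by analogy with dialkylzinc additions under the enantiomeric ligand, does not depend on the remote C5 centre, and would be confirmed on 9 by MTPA ester analysis.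

Step 5
Reactants: 9 (1R,2E,5S)-5-[(tert-butyldimethylsilyl)oxy]-1-(3,4-dimethoxyphenyl)dec-2-en-1-ol
Product: 10 (1R,2E,5S)-5-[(tert-butyldimethylsilyl)oxy]-1-(3,4-dimethoxyphenyl)dec-2-en-1-yl acetate
Conditions: Ac2O, Et3N, DMAP (cat.), CH2Cl2, 0 °C; NaHCO3 wash; used at once without chromatography
Reagents that add atoms: acetic anhydride, CC(=O)OC(C)=O
Why: Acyl transfer with nucleophilic catalysis under basic conditions at low temperature; no bond to C1 is broken, so its configuration is kept. Because 10 is an electron-rich benzylic allylic ester, it is kept away from acid and silica and taken on directly.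

Step 6
Reactants: 10 (1R,2E,5S)-5-[(tert-butyldimethylsilyl)oxy]-1-(3,4-dimethoxyphenyl)dec-2-en-1-yl acetate
Product: 12 (1E,3R,5S)-5-[(tert-butyldimethylsilyl)oxy]-1-(3,4-dimethoxyphenyl)dec-1-en-3-yl acetate, via palladated 1,3-dioxan-2-ylium 11 (not isolated)
Conditions: PdCl2(MeCN)2 (5 mol%), THF, 0 °C → rt
Reagents that add atoms: none
Why: The reaction type is the PdCl2(MeCN)2-catalysed 1,3-transposition of an allylic ester, a cyclisation-induced and formally [3,3] rearrangement. Divalent palladium binds the C2=C3 alkene of 10 on the face away from the acetate and makes C3 electrophilic; the acetate carbonyl oxygen then adds to C3 in a 6-endo-trig anti-oxypalladation, giving the chair 1,3-dioxan-2-ylium 11 with a C–Pd bond at C2. This transient ring is the only ring closed and it does not survive: anti-elimination of palladium and the C1–O bond opens it and places the new alkene at C1=C2. Because oxygen leaves C1 and arrives at C3 on the same face of the three-carbon unit, the configuration of C1 (set in step 4) controls the one new stereocentre, C3 (R in 12), through a chair in which the aryl group, the palladium and the C4 chain are all equatorial. The equatorial aryl group also accounts for the E geometry of the new styrene. The position of equilibrium is secured by the substrate, since the alkene of 12 is conjugated with the dimethoxyphenyl ring and that of 10 is not. The step needs the palladium-bound pathway to outrun heterolysis of the dimethoxybenzylic C1–O bond, which would give a planar allyl cation and the C3 epimer; a weakly ionising ether solvent, low temperature, acid-free substrate and a catalyst kept divalent work in that direction, and the silyl ether keeps the C5 oxygen from competing as an internal nucleophile.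

Step 7
Reactants: 12 (1E,3R,5S)-5-[(tert-butyldimethylsilyl)oxy]-1-(3,4-dimethoxyphenyl)dec-1-en-3-yl acetate
Product: 13 (3S,5S)-5-[(tert-butyldimethylsilyl)oxy]-1-(3,4-dimethoxyphenyl)decan-3-yl acetate
Conditions: NBSH (excess, in portions), Et3N, CH2Cl2, rt
Reagents that add atoms: none
Why: Diimide, released at room temperature from NBSH and Et3N, transfers two hydrogens to the C1=C2 bond in a concerted syn fashion and should neither hydrogenolyse the allylic C3–O bond nor touch arene, ester or silyl ether. C3 is unchanged in space; its descriptor becomes S only because C2 now ranks below C4.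

Step 8
Reactants: 13 (3S,5S)-5-[(tert-butyldimethylsilyl)oxy]-1-(3,4-dimethoxyphenyl)decan-3-yl acetate
Product: 14 (3S,5S)-1-(3,4-dimethoxyphenyl)-5-hydroxydecan-3-yl acetate
Conditions: HF·pyridine, pyridine, THF, 0 °C → rt
Reagents that add atoms: none
Why: Fluoride-assisted cleavage of the Si–O bond in a pyridine-buffered, weakly acidic medium. No alkoxide is formed, so migration of the acetyl group from O3 to O5 through a six-membered orthoester should be suppressed and the acetate is not cleaved.

## Compound list

1 | racemic 2-pentyloxirane (1,2-epoxyheptane) | CCCCCC1CO1 | starting material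
2 | (2S)-2-pentyloxirane | CCCCC[C@H]1CO1 | intermediate
3 | lithium acetylide–ethylenediamine complex | [Li]C#C.NCCN | starting material
4 | (4S)-non-1-yn-4-ol | CCCCC[C@H](O)CC#C | intermediate
5 | tert-butyldimethyl{[(4S)-non-1-yn-4-yl]oxy}silane | CCCCC[C@H](O[Si](C)(C)C(C)(C)C)CC#C | intermediate
6 | 3,4-dimethoxybenzaldehyde (veratraldehyde) | COc1ccc(C=O)cc1OC | starting material
7 | tert-butyl{[(1E,4S)-1-(dicyclohexylboranyl)non-1-en-4-yl]oxy}dimethylsilane (not isolated) | CCCCC[C@H](O[Si](C)(C)C(C)(C)C)C/C=C/B(C1CCCCC1)C1CCCCC1 | intermediate
8 | {(1E,4S)-4-[(tert-butyldimethylsilyl)oxy]non-1-en-1-yl}(methyl)zinc (not isolated) | CCCCC[C@H](O[Si](C)(C)C(C)(C)C)C/C=C/[Zn]C | intermediate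
9 | (1R,2E,5S)-5-[(tert-butyldimethylsilyl)oxy]-1-(3,4-dimethoxyphenyl)dec-2-en-1-ol | CCCCC[C@H](O[Si](C)(C)C(C)(C)C)C/C=C/[C@@H](O)c1ccc(OC)c(OC)c1 | intermediate
10 | (1R,2E,5S)-5-[(tert-butyldimethylsilyl)oxy]-1-(3,4-dimethoxyphenyl)dec-2-en-1-yl acetate | CCCCC[C@H](O[Si](C)(C)C(C)(C)C)C/C=C/[C@@H](OC(C)=O)c1ccc(OC)c(OC)c1 | intermediate
11 | zwitterionic chair 2-methyl-1,3-dioxan-2-ylium from 10 with PdCl2 on the central ring carbon (old C2), the aryl group on old C1 and the (2S)-2-[(tert-butyldimethylsilyl)oxy]heptyl group on old C3; all three equatorial, aryl and side chain cis, palladium trans to both (not isolated) | CCCCC[C@H](O[Si](C)(C)C(C)(C)C)C[C@@H]1[C@@H]([Pd-](Cl)Cl)[C@H](c2ccc(OC)c(OC)c2)[O+]=C(C)O1 | intermediate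
12 | (1E,3R,5S)-5-[(tert-butyldimethylsilyl)oxy]-1-(3,4-dimethoxyphenyl)dec-1-en-3-yl acetate | CCCCC[C@H](O[Si](C)(C)C(C)(C)C)C[C@H](/C=C/c1ccc(OC)c(OC)c1)OC(C)=O | intermediate
13 | (3S,5S)-5-[(tert-butyldimethylsilyl)oxy]-1-(3,4-dimethoxyphenyl)decan-3-yl acetate | CCCCC[C@H](O[Si](C)(C)C(C)(C)C)C[C@H](CCc1ccc(OC)c(OC)c1)OC(C)=O | intermediate
14 | (3S,5S)-1-(3,4-dimethoxyphenyl)-5-hydroxydecan-3-yl acetate | CCCCC[C@H](O)C[C@H](CCc1ccc(OC)c(OC)c1)OC(C)=O | target

## Step count and least certain steps

Total: 8 steps. Longest linear sequence: 8 steps (1 to 14); 3 and 6 are used as purchased.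

Step 6 (key step). The most likely failure is heterolysis of the dimethoxybenzylic C1–O bond running alongside the palladium-bound cyclisation. The allyl cation so formed recombines on either face, so chirality transfer would be incomplete and the C3 epimer of 12 would appear; loss of a proton to a diene is a second outlet.
- Fallback (sets out from 5 and 6, rejoins at 12): C3 is made by reagent-controlled reduction and not by transfer from C1.
- Deprotonation of 5 with n-BuLi (THF, −78 °C) gives {(4S)-4-[(tert-butyldimethylsilyl)oxy]non-1-yn-1-yl}lithium F1.
- F1 adds to 6 to give (1RS,5S)-5-[(tert-butyldimethylsilyl)oxy]-1-(3,4-dimethoxyphenyl)dec-2-yn-1-ol F2 as both C1 epimers.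
- A Meyer–Schuster rearrangement (Ph3PAuNTf2 cat., MeOH, toluene, rt) erases C1 and should give (1E,5S)-5-[(tert-butyldimethylsilyl)oxy]-1-(3,4-dimethoxyphenyl)dec-1-en-3-one F3.
- Corey–Bakshi–Shibata reduction ((S)-Me-CBS, catecholborane, toluene, −78 °C, styrenyl arm as the large group) should give (1E,3R,5S)-5-[(tert-butyldimethylsilyl)oxy]-1-(3,4-dimethoxyphenyl)dec-1-en-3-ol F4.
- Ac2O, Et3N and DMAP then give 12.

Step 4. Facial selectivity may be eroded with this electron-rich, slowly reacting aldehyde (uncatalysed background addition), and methyl transfer or incomplete boron-to-zinc exchange may compete.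
- Fallback (sets out from 5 and 6, rejoins at 9): alkynylation followed by trans-reduction.
- 5 and Et2Zn in hot toluene give ethyl{(4S)-4-[(tert-butyldimethylsilyl)oxy]non-1-yn-1-yl}zinc F5.
- With (R)-BINOL and Ti(OiPr)4, F5 should add to 6 to give (1S,5S)-5-[(tert-butyldimethylsilyl)oxy]-1-(3,4-dimethoxyphenyl)dec-2-yn-1-ol F6 (S here is the same arrangement in space as 1R in 9).
- Hydroxyl-directed trans-hydroalumination with NaAlH2(OCH2CH2OMe)2 in THF then gives 9.

Step 5. Ionisation of the newly formed benzylic acetate during work-up or concentration would cause a premature, non-stereospecific shift or solvolysis before the catalyst is present.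
- Fallback (sets out from 5 and 6, rejoins at 10): the addition of step 4 is not worked up. The zinc alkoxide, methylzinc (1R,2E,5S)-5-[(tert-butyldimethylsilyl)oxy]-1-(3,4-dimethoxyphenyl)dec-2-en-1-olate F7, is acetylated in the same flask with Ac2O, so the acetate is formed under strictly non-acidic, non-aqueous conditions.

Step 7. Diimide may disproportionate faster than it reduces a conjugated trans-disubstituted alkene, leaving 12 unconverted even with a large excess.
- Fallback (sets out from 12, rejoins at 13): metal-catalysed homogeneous hydrogenation with H2 (1 atm) and RhCl(PPh3)3 in toluene–EtOH. This works by a different mechanism and is little given to allylic C–O hydrogenolysis. It makes no new compound (entry F0).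

## Further compounds

F1 | step 6 | {(4S)-4-[(tert-butyldimethylsilyl)oxy]non-1-yn-1-yl}lithium | CCCCC[C@H](O[Si](C)(C)C(C)(C)C)CC#C[Li]
F2 | step 6 | (1RS,5S)-5-[(tert-butyldimethylsilyl)oxy]-1-(3,4-dimethoxyphenyl)dec-2-yn-1-ol | CCCCC[C@H](O[Si](C)(C)C(C)(C)C)CC#CC(O)c1ccc(OC)c(OC)c1
F3 | step 6 | (1E,5S)-5-[(tert-butyldimethylsilyl)oxy]-1-(3,4-dimethoxyphenyl)dec-1-en-3-one | CCCCC[C@H](O[Si](C)(C)C(C)(C)C)CC(=O)/C=C/c1ccc(OC)c(OC)c1
F4 | step 6 | (1E,3R,5S)-5-[(tert-butyldimethylsilyl)oxy]-1-(3,4-dimethoxyphenyl)dec-1-en-3-ol | CCCCC[C@H](O[Si](C)(C)C(C)(C)C)C[C@@H](O)/C=C/c1ccc(OC)c(OC)c1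
F5 | step 4 | ethyl{(4S)-4-[(tert-butyldimethylsilyl)oxy]non-1-yn-1-yl}zinc | CCCCC[C@H](O[Si](C)(C)C(C)(C)C)CC#C[Zn]CC
F6 | step 4 | (1S,5S)-5-[(tert-butyldimethylsilyl)oxy]-1-(3,4-dimethoxyphenyl)dec-2-yn-1-ol | CCCCC[C@H](O[Si](C)(C)C(C)(C)C)CC#C[C@@H](O)c1ccc(OC)c(OC)c1
F7 | step 5 | methylzinc (1R,2E,5S)-5-[(tert-butyldimethylsilyl)oxy]-1-(3,4-dimethoxyphenyl)dec-2-en-1-olate | CCCCC[C@H](O[Si](C)(C)C(C)(C)C)C/C=C/[C@@H](O[Zn]C)c1ccc(OC)c(OC)c1
F0 | step 7 | none | none
A1 | alternative 1 | (2R,4R)-1,2:4,5-diepoxypentane | C1[C@H](O1)C[C@@H]1CO1
A2 | alternative 1 | (2S)-1-[(2R)-oxiran-2-yl]heptan-2-ol | CCCCC[C@H](O)C[C@@H]1CO1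
A3 | alternative 2 | (5S)-5-pentyldihydrofuran-2(3H)-one | CCCCC[C@H]1CCC(=O)O1
A4 | alternative 2 | 4-(2-iodoethyl)-1,2-dimethoxybenzene | COc1ccc(CCI)cc1OC
A5 | alternative 2 | (3S,5S)-3-[2-(3,4-dimethoxyphenyl)ethyl]-5-pentyldihydrofuran-2(3H)-one | CCCCC[C@H]1C[C@H](CCc2ccc(OC)c(OC)c2)C(=O)O1
A6 | alternative 2 | (3S,5S)-3-[2-(3,4-dimethoxyphenyl)ethyl]-5-hydroxydecan-2-one | CCCCC[C@H](O)C[C@H](CCc1ccc(OC)c(OC)c1)C(C)=O
A7 | alternative 3 | 3-(3,4-dimethoxyphenyl)propyl N,N-diisopropylcarbamate | COc1ccc(CCCOC(=O)N(C(C)C)C(C)C)cc1OC
A8 | alternative 3 | tert-butyldimethyl{[(2R)-1-(4,4,5,5-tetramethyl-1,3,2-dioxaborolan-2-yl)heptan-2-yl]oxy}silane | CCCCC[C@H](O[Si](C)(C)C(C)(C)C)CB1OC(C)(C)C(C)(C)O1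
A9 | alternative 3 | tert-butyl{[(3S,5S)-1-(3,4-dimethoxyphenyl)-3-(4,4,5,5-tetramethyl-1,3,2-dioxaborolan-2-yl)decan-5-yl]oxy}dimethylsilane | CCCCC[C@H](O[Si](C)(C)C(C)(C)C)C[C@H](CCc1ccc(OC)c(OC)c1)B1OC(C)(C)C(C)(C)O1
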